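**Plan**

1. Retrosynthesis: the aryl–C7′ (carbinol) bond is cut first. The C3 hydroxymethyl (C9–OH) and the C4 carbinol carbon (C7′) are cis on the oxolane ring and 1,4-related (O–C9–C3–C4–C7′), so C7′ can be stored as the anomeric carbon of a cis-fused furo[3,4-c]furan lactol, which an aryl Grignard reagent opens.
2. The lactol is cut back to a 4-vinyl oxolane (C=C cleavage), the oxolane O1–C2 bond to a benzylic 1,4-diol, and the C2–C3 bond by an aldol to silylated vanillin and (R)-4-vinylbutyrolactone (from furan-2(5H)-one and a vinylboron reagent).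
3. Forward order: butyrolactone ring (asymmetric vinyl addition), aldol, reduction to the triol, oxolane ring by benzylic SN1 closure, lactol ring by oxidative cleavage, aryl addition with lactol opening, desilylation.
4. Stereochemistry: C4 from the chiral rhodium catalyst; C3 by anti approach in the aldol; C2 by reversible cation closure (both carbinol epimers converge on 2,3-trans); C7′ by attack on the convex face of the magnesium-bridged opened lactol (both anomers converge on R).

Key step: step 8

Remark on the chemistry: compounds 7, 8 and 10 are carried as mixtures at one carbinol centre that a later step destroys, and lactol 12 as both anomers; their SMILES leave that centre open. Oxolane atoms are numbered as in the target (O1, C2 aryl, C3 CH2OH, C4 side chain, C5).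

**Step 1**
Reactants: 1 vanillin
Product: 2 4-(tert-butyldimethylsilyloxy)-3-methoxybenzaldehyde
Conditions: TBSCl, imidazole, DMF, rt
Reagents that add atoms: tert-butyldimethylsilyl chloride, CC(C)(C)[Si](C)(C)Cl
Why: Imidazole-mediated silyl ether formation masks the phenol, so that the aldehyde is not deactivated as a phenoxide toward the lactone enolate in step 3 and the group can be removed at the end without acid or hydrogen.

**Step 2**
Reactants: 3 furan-2(5H)-one; 4 potassium vinyltrifluoroborate
Product: 5 (R)-4-vinyldihydrofuran-2(3H)-one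
Conditions: [Rh(cod)2]BF4 (3 mol %), (R)-BINAP (3.3 mol %), toluene/H2O (10:1), 100 °C
Reagents that add atoms: none
Why: Rhodium-catalysed asymmetric 1,4-addition of an alkenylboron reagent to an unsaturated lactone (Hayashi–Miyaura reaction), in which the (R)-BINAP–rhodium complex selects one face of the planar butenolide and should set the R centre that becomes C4 of the target, the only centre that needs an external chiral source (the ligand antipode follows the usual enone-face model and is to be confirmed on the product).

**Step 3**
Reactants: 5 (R)-4-vinyldihydrofuran-2(3H)-one; 2 4-(tert-butyldimethylsilyloxy)-3-methoxybenzaldehyde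
Product: 7 (3R,4S)-3-{[4-(tert-butyldimethylsilyloxy)-3-methoxyphenyl](hydroxy)methyl}-4-vinyldihydrofuran-2(3H)-one (both carbinol epimers), via lactone lithium enolate 6 (not isolated)
Conditions: LiN(i-Pr)2 (1.05 equiv), THF, −78 °C; then 2, −78 °C; AcOH quench at −78 °C
Reagents that add atoms: none
Why: Lithium enolate aldol addition in which the aldehyde approaches the enolate face anti to the 4-vinyl group, which should fix the trans relation of the two lactone substituents (C3 of the target), while the carbinol centre forms as a mixture that step 5 erases.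

**Step 4**
Reactants: 7 aldol adduct
Product: 8 (2S,3S)-2-{[4-(tert-butyldimethylsilyloxy)-3-methoxyphenyl](hydroxy)methyl}-3-vinylbutane-1,4-diol (both carbinol epimers)
Conditions: LiBH4 (2 equiv), THF, 0 °C → rt; aq. NH4Cl
Reagents that add atoms: none
Why: Hydride reduction of the lactone to the 1,4-diol with LiBH4, which should leave the aryl silyl ether and the alkene untouched and does not affect any stereocentre.

**Step 5**
Reactants: 8 triol
Product: 9 [(2R,3S,4S)-2-[4-(tert-butyldimethylsilyloxy)-3-methoxyphenyl]-4-vinyloxolan-3-yl]methanol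
Conditions: camphor-10-sulfonic acid (10 mol %), CH2Cl2 (0.02 M), 0 °C → rt
Reagents that add atoms: none
Why: Acid-catalysed SN1 cyclodehydration through the p-silyloxybenzylic cation, in which both carbinol epimers give the same planar cation, only the C5 hydroxyl can close a five-membered ring (the C9 hydroxyl would give an oxetane), and reversible closure should place the aryl group trans to the C3 hydroxymethyl (C2 set under thermodynamic control).

**Step 6**
Reactants: 9 vinyl oxolane alcohol
Product: 12 (3aS,4R,6aS)-4-[4-(tert-butyldimethylsilyloxy)-3-methoxyphenyl]tetrahydro-1H,3H-furo[3,4-c]furan-1-ol (both anomers), via vicinal diol 10 (not isolated), via open-chain hydroxy aldehyde 11 (not isolated)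
Conditions: OsO4 (2 mol %), NaIO4 (3 equiv), 2,6-lutidine (2 equiv), dioxane/H2O (3:1), rt
Reagents that add atoms: osmium tetroxide, O=[Os](=O)(=O)=O (catalytic oxygen carrier); sodium periodate, [Na+].[O-]I(=O)(=O)=O (terminal oxygen source)
Why: Lemieux–Johnson oxidative cleavage (osmylation, then periodate glycol cleavage) converts the vinyl group into a formyl group that the cis C3 hydroxymethyl traps at once as the cis-fused lactol, which locks C4 against epimerisation because a trans-fused 5,5 system cannot form.

**Step 7**
Reactants: 13 4-bromo-2-methoxyphenol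
Product: 14 (4-bromo-2-methoxyphenoxy)(tert-butyl)dimethylsilane
Conditions: TBSCl, imidazole, DMF, rt
Reagents that add atoms: tert-butyldimethylsilyl chloride, CC(C)(C)[Si](C)(C)Cl
Why: Imidazole-mediated silyl ether formation removes the acidic phenol proton so that the aryl bromide can be converted into a Grignard reagent.

**Step 8**
Reactants: 14 (4-bromo-2-methoxyphenoxy)(tert-butyl)dimethylsilane; 12 lactol
Product: 17 (R)-[4-(tert-butyldimethylsilyloxy)-3-methoxyphenyl]{(3S,4S,5R)-5-[4-(tert-butyldimethylsilyloxy)-3-methoxyphenyl]-4-(hydroxymethyl)oxolan-3-yl}methanol, via aryl Grignard reagent 15 (not isolated), via chelated open-chain magnesium alkoxide 16 (not isolated)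
Conditions: 14, Mg turnings, THF, 45 °C; then 12 added to 15 (3 equiv), CH2Cl2/THF, −78 → 0 °C; aq. NH4Cl
Reagents that add atoms: none
Why: The first equivalent of Grignard reagent 15 deprotonates lactol 12, whose two anomers open to the same bromomagnesium alkoxide 16 in which magnesium bridges the C9 alkoxide and the formyl oxygen (a seven-membered chelate that keeps the shape of the opened lactol ring, cis-fused to the oxolane), and a second equivalent adds to the formyl carbon. The closest known reaction type is the addition of aryl Grignard reagents to cis-fused γ-lactols, the ring-chain tautomers of γ-hydroxy aldehydes, read with the Cram chelate model. No ring is closed; the lactol ring is opened and the C9 hydroxyl is released. The new carbinol centre is controlled by the chelate: the aryl group should enter from the convex (exo) face, away from the oxolane ring, which gives the R configuration (the same relative arrangement as a 2,6-diexo furofuran). The step needs facial selectivity opposite to the non-chelated Felkin–Anh mode and chemoselectivity for the aldehyde; the cis relation of C3–CH2O and C4–CHO fixed in steps 3 and 6 secures the chelate, and the aryl silyl ethers are inert to the reagent.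

**Step 9**
Reactants: 17 bis-silyl ether
Product: 18 4-[(2R,3S,4S)-4-[(R)-hydroxy(4-hydroxy-3-methoxyphenyl)methyl]-3-(hydroxymethyl)oxolan-2-yl]-2-methoxyphenol (target)
Conditions: Bu4NF (2.2 equiv), AcOH (2.2 equiv), THF, 0 °C
Reagents that add atoms: none
Why: Fluoride-mediated desilylation of both aryl silyl ethers under acetic acid buffering, chosen because acid would ionise the p-hydroxybenzylic alcohol and close the second ring and hydrogenolysis would threaten the benzylic C–O bonds; no stereocentre is touched.

**Compound list**

1 | vanillin (4-hydroxy-3-methoxybenzaldehyde) | COc1cc(C=O)ccc1O | starting material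
2 | 4-(tert-butyldimethylsilyloxy)-3-methoxybenzaldehyde | COc1cc(C=O)ccc1O[Si](C)(C)C(C)(C)C | intermediate
3 | furan-2(5H)-one | O=C1OCC=C1 | starting material
4 | potassium vinyltrifluoroborate | [K+].C=C[B-](F)(F)F | starting material
5 | (R)-4-vinyldihydrofuran-2(3H)-one | C=C[C@@H]1COC(=O)C1 | intermediate
6 | lithium enolate of 5 (formed in the flask) | C=C[C@@H]1COC(O[Li])=C1 | intermediate
7 | (3R,4S)-3-{[4-(tert-butyldimethylsilyloxy)-3-methoxyphenyl](hydroxy)methyl}-4-vinyldihydrofuran-2(3H)-one, both carbinol epimers | C=C[C@@H]1COC(=O)[C@H]1C(O)c1ccc(O[Si](C)(C)C(C)(C)C)c(OC)c1 | intermediate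
8 | (2S,3S)-2-{[4-(tert-butyldimethylsilyloxy)-3-methoxyphenyl](hydroxy)methyl}-3-vinylbutane-1,4-diol, both carbinol epimers | C=C[C@H](CO)[C@@H](CO)C(O)c1ccc(O[Si](C)(C)C(C)(C)C)c(OC)c1 | intermediate
9 | [(2R,3S,4S)-2-[4-(tert-butyldimethylsilyloxy)-3-methoxyphenyl]-4-vinyloxolan-3-yl]methanol | C=C[C@@H]1CO[C@@H](c2ccc(O[Si](C)(C)C(C)(C)C)c(OC)c2)[C@@H]1CO | intermediate
10 | 1-[(3S,4S,5R)-5-[4-(tert-butyldimethylsilyloxy)-3-methoxyphenyl]-4-(hydroxymethyl)oxolan-3-yl]ethane-1,2-diol, both carbinol epimers (formed in the flask) | OCC(O)[C@@H]1CO[C@@H](c2ccc(O[Si](C)(C)C(C)(C)C)c(OC)c2)[C@@H]1CO | intermediate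
11 | (3S,4S,5R)-5-[4-(tert-butyldimethylsilyloxy)-3-methoxyphenyl]-4-(hydroxymethyl)oxolane-3-carbaldehyde (open form of 12, formed in the flask) | O=C[C@@H]1CO[C@@H](c2ccc(O[Si](C)(C)C(C)(C)C)c(OC)c2)[C@@H]1CO | intermediate
12 | (3aS,4R,6aS)-4-[4-(tert-butyldimethylsilyloxy)-3-methoxyphenyl]tetrahydro-1H,3H-furo[3,4-c]furan-1-ol, cis-fused lactol, both anomers | OC1OC[C@H]2[C@H](c3ccc(O[Si](C)(C)C(C)(C)C)c(OC)c3)OC[C@@H]12 | intermediate
13 | 4-bromo-2-methoxyphenol | COc1cc(Br)ccc1O | starting material
14 | (4-bromo-2-methoxyphenoxy)(tert-butyl)dimethylsilane | COc1cc(Br)ccc1O[Si](C)(C)C(C)(C)C | intermediate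
15 | [4-(tert-butyldimethylsilyloxy)-3-methoxyphenyl]magnesium bromide (formed in the flask) | COc1cc([Mg]Br)ccc1O[Si](C)(C)C(C)(C)C | intermediate
16 | bromomagnesium alkoxide of 11, magnesium bridging the alkoxide and the formyl oxygen (formed in the flask) | O=C[C@@H]1CO[C@@H](c2ccc(O[Si](C)(C)C(C)(C)C)c(OC)c2)[C@@H]1CO[Mg]Br | intermediate
17 | (R)-[4-(tert-butyldimethylsilyloxy)-3-methoxyphenyl]{(3S,4S,5R)-5-[4-(tert-butyldimethylsilyloxy)-3-methoxyphenyl]-4-(hydroxymethyl)oxolan-3-yl}methanol | COc1cc([C@H](O)[C@@H]2CO[C@@H](c3ccc(O[Si](C)(C)C(C)(C)C)c(OC)c3)[C@@H]2CO)ccc1O[Si](C)(C)C(C)(C)C | intermediate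
18 | 4-[(2R,3S,4S)-4-[(R)-hydroxy(4-hydroxy-3-methoxyphenyl)methyl]-3-(hydroxymethyl)oxolan-2-yl]-2-methoxyphenol | COc1cc([C@H](O)[C@@H]2CO[C@@H](c3ccc(O)c(OC)c3)[C@@H]2CO)ccc1O | target

**Step count and risks**

Total step count: 9. Longest linear sequence: 7 steps (3 → 5 → 7 → 8 → 9 → 12 → 17 → 18).

Steps most likely to fail:

1. Step 8. The risk is poor facial selectivity: if the opened lactol reacts through a non-chelated Felkin–Anh arrangement instead of the magnesium-bridged one, the C7′ epimer would form. The fallback exchanges the roles of nucleophile and carbonyl substituent, so that Felkin–Anh control gives the needed isomer. It sets out from 12 and comes back at 18. Fétizon oxidation of 12 (Ag2CO3 on Celite, toluene, reflux) should give the cis-fused lactone F1. The aryllithium made from 14 (n-BuLi, THF, −78 °C) should add once to F1, since the lithium hemiketalate does not collapse in the cold, to give the hydroxy ketone F2. Silylation of the primary hydroxyl (TBSCl, imidazole, DMF) gives the silyl ether F3, which can no longer chelate. Reduction with LiBH(s-Bu)3 in THF at −78 °C should deliver hydride anti to the branched C3 side of the ring with the aryl group eclipsing the C4 hydrogen, giving the (R)-alcohol F4. Bu4NF/AcOH then removes all three silyl groups to give 18.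

2. Step 2. The risks are slow addition to the weakly reactive butenolide, migration of the vinyl double bond into conjugation at 100 °C, or insufficient enantioselectivity. The fallback replaces asymmetric catalysis by a racemic addition and a classical resolution. It sets out from 3 and comes back at 5. Copper-mediated conjugate addition of vinylmagnesium bromide to 3 (CuBr·SMe2, Me3SiCl, THF, −78 °C) should give the racemic lactone F5. Ring opening with (S)-1-phenylethylamine (AlMe3, CH2Cl2) gives two diastereomeric hydroxy amides, from which the (R,S) isomer F6 is separated by crystallisation or chromatography. Acid-promoted relactonisation (TsOH·H2O, toluene, 80 °C) returns 5.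

3. Step 5. The risks are incomplete control of the C2 configuration in the cation closure, elimination of the benzylic cation to a styrene, or loss of the aryl silyl ether under acid. The fallback closes the ring through a p-quinone methide under near-neutral conditions. It sets out from 8 and comes back at 9. Desilylation of 8 (Bu4NF/AcOH, THF, 0 °C) gives the free phenol F7. In hexafluoroisopropanol at rt to 40 °C the p-hydroxybenzylic alcohol should ionise to the p-quinone methide, and reversible intramolecular oxa-1,6-addition of the C5 hydroxyl should give the 2,3-trans oxolane phenol F8 under thermodynamic control. Phenoxide-selective silylation (NaH, 1.0 equiv, then TBSCl, THF, 0 °C) returns 9.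

**Further compounds**

F1 | step 8 | (3aS,4R,6aS)-4-[4-(tert-butyldimethylsilyloxy)-3-methoxyphenyl]tetrahydro-1H,3H-furo[3,4-c]furan-1-one | O=C1OC[C@H]2[C@H](c3ccc(O[Si](C)(C)C(C)(C)C)c(OC)c3)OC[C@@H]12
F2 | step 8 | [4-(tert-butyldimethylsilyloxy)-3-methoxyphenyl]{(3S,4S,5R)-5-[4-(tert-butyldimethylsilyloxy)-3-methoxyphenyl]-4-(hydroxymethyl)oxolan-3-yl}methanone | COc1cc(C(=O)[C@@H]2CO[C@@H](c3ccc(O[Si](C)(C)C(C)(C)C)c(OC)c3)[C@@H]2CO)ccc1O[Si](C)(C)C(C)(C)C
F3 | step 8 | [4-(tert-butyldimethylsilyloxy)-3-methoxyphenyl]{(3S,4S,5R)-5-[4-(tert-butyldimethylsilyloxy)-3-methoxyphenyl]-4-[(tert-butyldimethylsilyloxy)methyl]oxolan-3-yl}methanone | COc1cc(C(=O)[C@@H]2CO[C@@H](c3ccc(O[Si](C)(C)C(C)(C)C)c(OC)c3)[C@@H]2CO[Si](C)(C)C(C)(C)C)ccc1O[Si](C)(C)C(C)(C)C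
F4 | step 8 | (R)-[4-(tert-butyldimethylsilyloxy)-3-methoxyphenyl]{(3S,4S,5R)-5-[4-(tert-butyldimethylsilyloxy)-3-methoxyphenyl]-4-[(tert-butyldimethylsilyloxy)methyl]oxolan-3-yl}methanol | COc1cc([C@H](O)[C@@H]2CO[C@@H](c3ccc(O[Si](C)(C)C(C)(C)C)c(OC)c3)[C@@H]2CO[Si](C)(C)C(C)(C)C)ccc1O[Si](C)(C)C(C)(C)C
F5 | step 2 | racemic 4-vinyldihydrofuran-2(3H)-one | C=CC1COC(=O)C1
F6 | step 2 | (R)-3-(hydroxymethyl)-N-[(S)-1-phenylethyl]pent-4-enamide | C=C[C@H](CO)CC(=O)N[C@@H](C)c1ccccc1
F7 | step 5 | (2S,3S)-2-[hydroxy(4-hydroxy-3-methoxyphenyl)methyl]-3-vinylbutane-1,4-diol, both carbinol epimers | C=C[C@H](CO)[C@@H](CO)C(O)c1ccc(O)c(OC)c1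
F8 | step 5 | 4-[(2R,3S,4S)-3-(hydroxymethyl)-4-vinyloxolan-2-yl]-2-methoxyphenol | C=C[C@@H]1CO[C@@H](c2ccc(O)c(OC)c2)[C@@H]1CO
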